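The route rests on cutting the cycloheptane at C5–C6 and the cyclobutane at C7–C8 (tricyclo[5.4.0.0^{2,8}]undecane numbering: C6 carries the angelate, C7 the quaternary methyl, C8 is the CH next to the C9 ketone). In one pot a C5 sulfonyl carbanion is acylated by a C6 methyl ester (seven-membered ring) and the derived keto sulfone dianion opens a C8–C9 epoxide through C7 (4-exo-tet, cyclobutane). The step exploits that C6 is oxygenated, so it can serve first as acyl acceptor and then acidify C7–H, and that C8 lies beside oxygenated C9. The precursor is a Diels–Alder-derived cyclohexene oxide bearing a sulfonylated C2 side chain and a propanoate arm at C1.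

Key step: step 9

Remark: C1–C11 are the target locants just defined and are used for the tricyclic intermediates; centres that are later planarised (C7 in 12–14, C5 in 14 and 15, the enol ether geometry in 7–11) are carried as mixtures.

Step 1
Reactants: 1 ethyl (2E,4E)-hexa-2,4-dienoate (ethyl sorbate)
Product: 3 ethyl (3E)-2,2-dimethylhexa-3,5-dienoate, via ethyl (3E)-2-methylhexa-3,5-dienoate 2 (not isolated)
Conditions: LiN(iPr)2, DMPU, THF, −78 °C, MeI; then LiN(iPr)2, MeI, −78 to 0 °C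
Reagents that add atoms: iodomethane CI
Why: Deconjugative α-alkylation of the extended ester enolate: each deprotonation gives the trienolate, which MeI attacks at the α-carbon, so two rounds install the gem-dimethyl group and leave the (3E)-diene; no stereocentre is formed.

Step 2
Reactants: 3 ethyl (3E)-2,2-dimethylhexa-3,5-dienoate, 4 (3E)-pent-3-en-2-one
Product: 5 ethyl 2-[(1R,5R,6S)-6-acetyl-5-methylcyclohex-2-en-1-yl]-2-methylpropanoate
Conditions: (R)-3,3-diphenyl-1-(2-methylphenyl)tetrahydro-1H,3H-pyrrolo[1,2-c][1,3,2]oxazaborole (20 mol%), HN(SO2CF3)2 (20 mol%), CH2Cl2, −78 to −20 °C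
Reagents that add atoms: none
Why: Chiral-Lewis-acid-catalysed Diels–Alder reaction: ortho regiochemistry and the endo transition state should put the acetyl group cis to the ring C1 side chain, the E-enone keeps methyl trans to acetyl, and the catalyst (the enantiomer that blocks the enone face leading to the antipode, taken here as R) sets the absolute configuration of all three centres.

Step 3
Reactants: 5 ethyl 2-[(1R,5R,6S)-6-acetyl-5-methylcyclohex-2-en-1-yl]-2-methylpropanoate, 6 (methoxymethyl)triphenylphosphonium chloride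
Product: 7 ethyl 2-[(1R,5R,6S)-6-(1-methoxyprop-1-en-2-yl)-5-methylcyclohex-2-en-1-yl]-2-methylpropanoate (E/Z mixture)
Conditions: KN(SiMe3)2, THF, 0 to 23 °C
Reagents that add atoms: none
Why: Wittig olefination of the methyl ketone with the methoxymethylene ylide masks the ketone as an enol ether, the latent C6 ester; the hindered ester is inert and the ylide is not expected to epimerise the ring CH next to the ketone.

Step 4
Reactants: 7 ethyl 2-[(1R,5R,6S)-6-(1-methoxyprop-1-en-2-yl)-5-methylcyclohex-2-en-1-yl]-2-methylpropanoate, 8 methyl phenyl sulfone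
Product: 9 3-[(1R,5R,6S)-6-(1-methoxyprop-1-en-2-yl)-5-methylcyclohex-2-en-1-yl]-3-methyl-1-(phenylsulfonyl)butan-2-one
Conditions: n-BuLi (2.5 equiv, with 2.5 equiv of 8), THF, −78 to 23 °C; aq NH4Cl
Reagents that add atoms: none
Why: Claisen-type acylation of (phenylsulfonyl)methyllithium by the hindered ester should give the keto sulfone, whose immediate deprotonation by the second equivalent prevents over-addition; the enol ether is untouched.

Step 5
Reactants: 9 3-[(1R,5R,6S)-6-(1-methoxyprop-1-en-2-yl)-5-methylcyclohex-2-en-1-yl]-3-methyl-1-(phenylsulfonyl)butan-2-one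
Product: 10 (2R)-3-[(1R,5R,6S)-6-(1-methoxyprop-1-en-2-yl)-5-methylcyclohex-2-en-1-yl]-3-methyl-1-(phenylsulfonyl)butan-2-ol
Conditions: (R)-1-methyl-3,3-diphenyltetrahydro-1H,3H-pyrrolo[1,2-c][1,3,2]oxazaborole (20 mol%), catecholborane, toluene, −78 to −40 °C; aq NaOH
Reagents that add atoms: none
Why: Corey–Bakshi–Shibata reduction: with the tert-alkyl group as the large and the sulfonylmethyl as the small substituent, the (R)-catalyst should deliver hydride to give the (2R)-carbinol (the future C4 acetate centre), and catecholborane at low temperature leaves both alkenes alone.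

Step 6
Reactants: 10 (2R)-3-[(1R,5R,6S)-6-(1-methoxyprop-1-en-2-yl)-5-methylcyclohex-2-en-1-yl]-3-methyl-1-(phenylsulfonyl)butan-2-ol
Product: 11 tert-butyl{[(2R)-3-[(1R,5R,6S)-6-(1-methoxyprop-1-en-2-yl)-5-methylcyclohex-2-en-1-yl]-3-methyl-1-(phenylsulfonyl)butan-2-yl]oxy}dimethylsilane
Conditions: TBSOTf, 2,6-lutidine, CH2Cl2, −78 to 0 °C
Reagents that add atoms: tert-butyldimethylsilyl trifluoromethanesulfonate CC(C)(C)[Si](C)(C)OS(=O)(=O)C(F)(F)F
Why: Silylation with the silyl triflate and a hindered base protects the neopentyl alcohol so that it survives the oxidation and the carbanion chemistry.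

Step 7
Reactants: 11 tert-butyl{[(2R)-3-[(1R,5R,6S)-6-(1-methoxyprop-1-en-2-yl)-5-methylcyclohex-2-en-1-yl]-3-methyl-1-(phenylsulfonyl)butan-2-yl]oxy}dimethylsilane
Product: 12 methyl 2-[(1S,2R,6R)-2-{(3R)-3-[(tert-butyldimethylsilyl)oxy]-2-methyl-4-(phenylsulfonyl)butan-2-yl}-6-methylcyclohex-3-en-1-yl]propanoate (epimers at the propanoate α-carbon)
Conditions: pyridinium chlorochromate C5H5NH[CrO3Cl], NaOAc, CH2Cl2, 23 °C
Reagents that add atoms: pyridinium chlorochromate [O-][Cr](=O)(=O)Cl.c1cc[nH+]cc1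
Why: Oxidation of an enol ether by pyridinium chlorochromate (chromate addition to the electron-rich alkene, then 1,2-hydride shift) should convert the methoxyvinyl group directly into the methyl ester; the new α-centre forms as a mixture, which does not matter because it is deprotonated in step 9.

Step 8
Reactants: 12 methyl 2-[(1S,2R,6R)-2-{(3R)-3-[(tert-butyldimethylsilyl)oxy]-2-methyl-4-(phenylsulfonyl)butan-2-yl}-6-methylcyclohex-3-en-1-yl]propanoate
Product: 13 methyl 2-[(1R,2R,3S,4R,6S)-2-{(3R)-3-[(tert-butyldimethylsilyl)oxy]-2-methyl-4-(phenylsulfonyl)butan-2-yl}-4-methyl-7-oxabicyclo[4.1.0]heptan-3-yl]propanoate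
Conditions: mCPBA, NaHCO3, CH2Cl2, 0 °C
Reagents that add atoms: 3-chloroperoxybenzoic acid OOC(=O)c1cccc(Cl)c1
Why: Prilezhaev epoxidation: the peracid should approach the only alkene anti to the bulky allylic tert-alkyl substituent, giving the epoxide trans to both side chains, as needed for backside attack by C7.

Step 9
Reactants: 13 methyl 2-[(1R,2R,3S,4R,6S)-2-{(3R)-3-[(tert-butyldimethylsilyl)oxy]-2-methyl-4-(phenylsulfonyl)butan-2-yl}-4-methyl-7-oxabicyclo[4.1.0]heptan-3-yl]propanoate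
Product: 15 (1S,2S,4R,7R,8R,9S,11R)-4-[(tert-butyldimethylsilyl)oxy]-9-hydroxy-3,3,7,11-tetramethyl-5-(phenylsulfonyl)tricyclo[5.4.0.0^{2,8}]undecan-6-one (C5 epimers), via epoxy keto sulfone 14 (not isolated)
Conditions: LiN(SiMe3)2 (1.1 equiv), THF, −78 to −20 °C; then LiN(iPr)2 (2.5 equiv), DMPU, −78 to 23 °C; aq NH4Cl
Reagents that add atoms: none
Why: LiN(SiMe3)2 generates the C5 α-sulfonyl carbanion, which closes the seven-membered ring by 7-exo-trig acylation at the C6 methyl ester (a sulfone Dieckmann-type condensation) and rests as the enolate of keto sulfone 14; LiN(iPr)2 then removes C7–H to give the keto sulfone dianion, whose C7 terminus opens the epoxide at C8 by 4-exo-tet attack with inversion, forming the cyclobutane and the C9 alkoxide. The closest known reaction types are the γ-alkylation of 1,3-dicarbonyl-type dianions and the Stork epoxynitrile cyclisation, in which a stabilised carbanion prefers 4-exo over 5-endo opening. C8 is set by backside attack on the epoxide made in step 8, C9 is retained, and C7 is fixed by the tether: C6 is already tied through C5–C4–C3 to C2, so C6 must end cis to that chain and the methyl group is forced to the face of the C9–C11 bridge. The attack at C8 is a trans-diaxial (Fürst–Plattner) opening from the conformer with the bulky C3 group on C2 equatorial and the C7 arm on C1 axial, which is the favoured chair. The step needs acylation to outrun 5-exo opening of the epoxide by the C5 carbanion, and C- rather than O-alkylation of the dianion; the first is addressed by running the ester attack cold before any dianion is made, the second by the much higher nucleophilicity of the γ-carbon.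

Step 10
Reactants: 15 (1S,2S,4R,7R,8R,9S,11R)-4-[(tert-butyldimethylsilyl)oxy]-9-hydroxy-3,3,7,11-tetramethyl-5-(phenylsulfonyl)tricyclo[5.4.0.0^{2,8}]undecan-6-one
Product: 16 (1S,2S,4S,7R,8R,9S,11R)-4-[(tert-butyldimethylsilyl)oxy]-9-hydroxy-3,3,7,11-tetramethyltricyclo[5.4.0.0^{2,8}]undecan-6-one
Conditions: SmI2 (2.5 equiv), THF–MeOH, −78 °C
Reagents that add atoms: none
Why: Reductive desulfonylation of a β-keto sulfone by SmI2: electron transfer cleaves the C–S bond α to the ketone and methanol protonates the samarium enolate, faster than any reaction of the ketone or the silyl ether.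

Step 11
Reactants: 16 (1S,2S,4S,7R,8R,9S,11R)-4-[(tert-butyldimethylsilyl)oxy]-9-hydroxy-3,3,7,11-tetramethyltricyclo[5.4.0.0^{2,8}]undecan-6-one
Product: 17 (1S,2S,4S,7R,8R,11R)-4-[(tert-butyldimethylsilyl)oxy]-3,3,7,11-tetramethyltricyclo[5.4.0.0^{2,8}]undecane-6,9-dione
Conditions: Dess–Martin periodinane, NaHCO3, CH2Cl2, 0 to 23 °C
Reagents that add atoms: none
Why: Dess–Martin oxidation of the secondary C9 alcohol to the ketone under buffered conditions; C8 is a bridgehead and cannot epimerise.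

Step 12
Reactants: 17 (1S,2S,4S,7R,8R,11R)-4-[(tert-butyldimethylsilyl)oxy]-3,3,7,11-tetramethyltricyclo[5.4.0.0^{2,8}]undecane-6,9-dione
Product: 18 (1S,2S,4S,7R,8R,11R)-4-hydroxy-3,3,7,11-tetramethyltricyclo[5.4.0.0^{2,8}]undecane-6,9-dione
Conditions: HF·pyridine, THF, 0 °C
Reagents that add atoms: none
Why: Fluoride desilylation under buffered acidic conditions avoids base-induced β-elimination of the β-oxygenated ketone.

Step 13
Reactants: 18 (1S,2S,4S,7R,8R,11R)-4-hydroxy-3,3,7,11-tetramethyltricyclo[5.4.0.0^{2,8}]undecane-6,9-dione, 19 acetaldehyde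
Product: 20 (1S,2S,4S,6S,7R,8R,11R)-6-hydroxy-3,3,7,11-tetramethyl-9-oxotricyclo[5.4.0.0^{2,8}]undecan-4-yl acetate
Conditions: SmI2 (30 mol%), MeCHO (10 equiv), THF, −10 °C
Reagents that add atoms: none
Why: Evans–Tishchenko reduction: the samarium-bound hemiacetal formed from the C4 alcohol and acetaldehyde delivers hydride intramolecularly to the C6 ketone from the face of the C4 oxygen, so the new C6 alcohol should be trans (1,3-anti) to the C4 acetate; the C9 ketone has no neighbouring hydroxyl and is not reduced.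

Step 14
Reactants: 20 (1S,2S,4S,6S,7R,8R,11R)-6-hydroxy-3,3,7,11-tetramethyl-9-oxotricyclo[5.4.0.0^{2,8}]undecan-4-yl acetate, 21 (2Z)-2-methylbut-2-enoic acid (angelic acid)
Product: 22 (1S,2S,4S,6S,7R,8R,11R)-4-acetoxy-3,3,7,11-tetramethyl-9-oxotricyclo[5.4.0.0^{2,8}]undecan-6-yl (2Z)-2-methylbut-2-enoate
Conditions: 2,4,6-trichlorobenzoyl chloride, Et3N, toluene, 23 °C; then 20, 80 °C
Reagents that add atoms: none
Why: Yamaguchi esterification through the mixed 2,4,6-trichlorobenzoic anhydride acylates the hindered C6 alcohol without the nucleophilic catalyst that isomerises angelates to tiglates; the trans-1,3 arrangement disfavours acetyl migration.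

Compound list
1 | ethyl (2E,4E)-hexa-2,4-dienoate | C/C=C/C=C/C(=O)OCC | starting material
2 | ethyl (3E)-2-methylhexa-3,5-dienoate | C=C/C=C/C(C)C(=O)OCC | intermediate
3 | ethyl (3E)-2,2-dimethylhexa-3,5-dienoate | C=C/C=C/C(C)(C)C(=O)OCC | intermediate
4 | (3E)-pent-3-en-2-one | C/C=C/C(C)=O | starting material
5 | ethyl 2-[(1R,5R,6S)-6-acetyl-5-methylcyclohex-2-en-1-yl]-2-methylpropanoate | CCOC(=O)C(C)(C)[C@H]1[C@@H](C(C)=O)[C@H](C)CC=C1 | intermediate
6 | (methoxymethyl)triphenylphosphonium chloride | COC[P+](c1ccccc1)(c1ccccc1)c1ccccc1.[Cl-] | starting material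
7 | ethyl 2-[(1R,5R,6S)-6-(1-methoxyprop-1-en-2-yl)-5-methylcyclohex-2-en-1-yl]-2-methylpropanoate (E/Z mixture) | CCOC(=O)C(C)(C)[C@H]1[C@@H](C(C)=COC)[C@H](C)CC=C1 | intermediate
8 | methyl phenyl sulfone | CS(=O)(=O)c1ccccc1 | starting material
9 | 3-[(1R,5R,6S)-6-(1-methoxyprop-1-en-2-yl)-5-methylcyclohex-2-en-1-yl]-3-methyl-1-(phenylsulfonyl)butan-2-one | O=C(CS(=O)(=O)c1ccccc1)C(C)(C)[C@H]2[C@@H](C(C)=COC)[C@H](C)CC=C2 | intermediate
10 | (2R)-3-[(1R,5R,6S)-6-(1-methoxyprop-1-en-2-yl)-5-methylcyclohex-2-en-1-yl]-3-methyl-1-(phenylsulfonyl)butan-2-ol | O=S(=O)(c1ccccc1)C[C@H](O)C(C)(C)[C@H]2[C@@H](C(C)=COC)[C@H](C)CC=C2 | intermediate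
11 | tert-butyldimethylsilyl ether of 10 | O=S(=O)(c1ccccc1)C[C@H](O[Si](C)(C)C(C)(C)C)C(C)(C)[C@H]2[C@@H](C(C)=COC)[C@H](C)CC=C2 | intermediate
12 | methyl 2-[(1S,2R,6R)-2-{(3R)-3-[(tert-butyldimethylsilyl)oxy]-2-methyl-4-(phenylsulfonyl)butan-2-yl}-6-methylcyclohex-3-en-1-yl]propanoate (α-epimers) | O=S(=O)(c1ccccc1)C[C@H](O[Si](C)(C)C(C)(C)C)C(C)(C)[C@H]2[C@@H](C(C)C(=O)OC)[C@H](C)CC=C2 | intermediate
13 | methyl 2-[(1R,2R,3S,4R,6S)-2-{(3R)-3-[(tert-butyldimethylsilyl)oxy]-2-methyl-4-(phenylsulfonyl)butan-2-yl}-4-methyl-7-oxabicyclo[4.1.0]heptan-3-yl]propanoate (epoxide trans to both side chains) | O=S(=O)(c1ccccc1)C[C@H](O[Si](C)(C)C(C)(C)C)C(C)(C)[C@H]2[C@@H](C(C)C(=O)OC)[C@H](C)C[C@@H]3O[C@H]23 | intermediate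
14 | 6-[(tert-butyldimethylsilyl)oxy]-3,4-epoxy-1,5,5,9-tetramethyl-7-(phenylsulfonyl)decahydro-8H-benzo[7]annulen-8-one (C5–C6 bond closed, C7–C8 open; epimers at the sulfonyl carbon and at the ring CH(CH3) next to the ketone) | O=C1C(S(=O)(=O)c5ccccc5)[C@H](O[Si](C)(C)C(C)(C)C)C(C)(C)[C@H]2[C@@H](C1C)[C@H](C)C[C@@H]3O[C@H]23 | intermediate
15 | (1S,2S,4R,7R,8R,9S,11R)-4-[(tert-butyldimethylsilyl)oxy]-9-hydroxy-3,3,7,11-tetramethyl-5-(phenylsulfonyl)tricyclo[5.4.0.0^{2,8}]undecan-6-one (C5 epimers) | O=C1C(S(=O)(=O)c4ccccc4)[C@H](O[Si](C)(C)C(C)(C)C)C(C)(C)[C@H]2[C@@H]3[C@H](C)C[C@H](O)[C@H]2[C@@]31C | intermediate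
16 | (1S,2S,4S,7R,8R,9S,11R)-4-[(tert-butyldimethylsilyl)oxy]-9-hydroxy-3,3,7,11-tetramethyltricyclo[5.4.0.0^{2,8}]undecan-6-one | O=C1C[C@H](O[Si](C)(C)C(C)(C)C)C(C)(C)[C@H]2[C@@H]3[C@H](C)C[C@H](O)[C@H]2[C@@]31C | intermediate
17 | (1S,2S,4S,7R,8R,11R)-4-[(tert-butyldimethylsilyl)oxy]-3,3,7,11-tetramethyltricyclo[5.4.0.0^{2,8}]undecane-6,9-dione | O=C1C[C@H](O[Si](C)(C)C(C)(C)C)C(C)(C)[C@H]2[C@@H]3[C@H](C)CC(=O)[C@H]2[C@@]31C | intermediate
18 | (1S,2S,4S,7R,8R,11R)-4-hydroxy-3,3,7,11-tetramethyltricyclo[5.4.0.0^{2,8}]undecane-6,9-dione | O=C1C[C@H](O)C(C)(C)[C@H]2[C@@H]3[C@H](C)CC(=O)[C@H]2[C@@]31C | intermediate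
19 | acetaldehyde | CC=O | starting material
20 | (1S,2S,4S,6S,7R,8R,11R)-6-hydroxy-3,3,7,11-tetramethyl-9-oxotricyclo[5.4.0.0^{2,8}]undecan-4-yl acetate | O[C@H]1C[C@H](OC(C)=O)C(C)(C)[C@H]2[C@@H]3[C@H](C)CC(=O)[C@H]2[C@@]31C | intermediate
21 | (2Z)-2-methylbut-2-enoic acid (angelic acid) | C/C=C(/C)C(=O)O | starting material
22 | (1S,2S,4S,6S,7R,8R,11R)-4-acetoxy-3,3,7,11-tetramethyl-9-oxotricyclo[5.4.0.0^{2,8}]undecan-6-yl (2Z)-2-methylbut-2-enoate | C/C=C(/C)C(=O)O[C@H]1C[C@H](OC(C)=O)C(C)(C)[C@H]2[C@@H]3[C@H](C)CC(=O)[C@H]2[C@@]31C | target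

Total step count: 14
Longest linear sequence: 14 steps (from ethyl sorbate 1)

Steps most likely to fail

Step 9. The C5 sulfonyl carbanion may open the epoxide in a 5-exo mode before it acylates the hindered ester, or the silyloxy group may be lost by β-elimination while the carbanion waits. The fallback sets out from 12 and returns at 15, and separates the two closures so that no epoxide is present during the acylation. Alkene 12 is treated with LiN(SiMe3)2 alone, which can only give the Dieckmann-type product, 6-[(tert-butyldimethylsilyl)oxy]-1,5,5,9-tetramethyl-7-(phenylsulfonyl)-1,2,4a,5,6,7,9,9a-octahydro-8H-benzo[7]annulen-8-one F1. Epoxidation of F1 with mCPBA, anti to the C5 quaternary carbon, gives 14, now isolated. Then LiN(iPr)2 (2.2 equiv) forms the dianion for the 4-exo-tet closure to 15. In this fallback the two bonds form in successive operations.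

Step 2. The hindered diene terminus may react sluggishly, and regio- or facial selectivity may erode with the catalytic Lewis acid. The fallback sets out from 3 and returns at 5, using auxiliary control. Diene 3 reacts with (R)-4-benzyl-3-[(E)-but-2-enoyl]oxazolidin-2-one (C/C=C/C(=O)N1[C@H](Cc2ccccc2)COC1=O) and Et2AlCl in CH2Cl2 at −78 to −30 °C. The chelated s-cis imide is attacked anti to benzyl to give ethyl 2-[(1R,5R,6S)-6-{[(4R)-4-benzyl-2-oxo-1,3-oxazolidin-3-yl]carbonyl}-5-methylcyclohex-2-en-1-yl]-2-methylpropanoate F2. AlMe3 and MeNHOMe·HCl convert F2 into ethyl 2-[(1R,5R,6S)-6-[methoxy(methyl)carbamoyl]-5-methylcyclohex-2-en-1-yl]-2-methylpropanoate F3, and MeMgBr at −78 °C gives ketone 5.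

Step 7. The chromium oxidant may cleave the enol ether C=C bond oxidatively instead of inducing the hydride shift. The fallback sets out from 11 and returns at 12. Mild hydrolysis of the enol ether (Hg(OAc)2, aq THF) gives 2-[(1S,2R,6R)-2-{(3R)-3-[(tert-butyldimethylsilyl)oxy]-2-methyl-4-(phenylsulfonyl)butan-2-yl}-6-methylcyclohex-3-en-1-yl]propanal F4. Pinnick oxidation (NaClO2, NaH2PO4, 2-methylbut-2-ene) gives the corresponding propanoic acid F5, and Me3SiCHN2 in MeOH gives ester 12.

Further compounds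
F1 | step 9 | 6-[(tert-butyldimethylsilyl)oxy]-1,5,5,9-tetramethyl-7-(phenylsulfonyl)-1,2,4a,5,6,7,9,9a-octahydro-8H-benzo[7]annulen-8-one (ring centres as in 12; C7/C9 epimers) | O=C1C(S(=O)(=O)c5ccccc5)[C@H](O[Si](C)(C)C(C)(C)C)C(C)(C)[C@H]2[C@@H](C1C)[C@H](C)CC=C2
F2 | step 2 | ethyl 2-[(1R,5R,6S)-6-{[(4R)-4-benzyl-2-oxo-1,3-oxazolidin-3-yl]carbonyl}-5-methylcyclohex-2-en-1-yl]-2-methylpropanoate | CCOC(=O)C(C)(C)[C@H]1[C@@H](C(=O)N2[C@H](Cc3ccccc3)COC2=O)[C@H](C)CC=C1
F3 | step 2 | ethyl 2-[(1R,5R,6S)-6-[methoxy(methyl)carbamoyl]-5-methylcyclohex-2-en-1-yl]-2-methylpropanoate | CCOC(=O)C(C)(C)[C@H]1[C@@H](C(=O)N(C)OC)[C@H](C)CC=C1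
F4 | step 7 | 2-[(1S,2R,6R)-2-{(3R)-3-[(tert-butyldimethylsilyl)oxy]-2-methyl-4-(phenylsulfonyl)butan-2-yl}-6-methylcyclohex-3-en-1-yl]propanal (α-epimers) | O=S(=O)(c1ccccc1)C[C@H](O[Si](C)(C)C(C)(C)C)C(C)(C)[C@H]2[C@@H](C(C)C=O)[C@H](C)CC=C2
F5 | step 7 | 2-[(1S,2R,6R)-2-{(3R)-3-[(tert-butyldimethylsilyl)oxy]-2-methyl-4-(phenylsulfonyl)butan-2-yl}-6-methylcyclohex-3-en-1-yl]propanoic acid (α-epimers) | O=S(=O)(c1ccccc1)C[C@H](O[Si](C)(C)C(C)(C)C)C(C)(C)[C@H]2[C@@H](C(C)C(=O)O)[C@H](C)CC=C2
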